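**Plan**
- Retrosynthetic cuts, in order: C11=C12 (olefination, butenolide fragment); C4=C18; C3 taken out of ring A (bonds C2–C3 and C3–C4); the two O-acyl bonds; C7–O and C8–O; C8–C17; C9–C11; C9–C20. What remains is the R antipode of the Hajos–Parrish ketone.
- Forward order: ring B and a five-membered forerunner of ring A (C10–C1–C2–C4–C5) come with the starting ketone. Ring B is fully decorated on the trans-hydrindane, then C3 is inserted into the C2–C4 bond, C18 is added, and the butenolide is joined last.
- Enabling feature: in ring A the sp2 carbon C4 sits between the quaternary C5 (bearing C19, C6, C10) and C3, which is followed only by CH2 groups. Read as C4=O, this is a cyclopentanone plus one CH2. Only the C2–C4 bond should migrate, and only the C3=C4 olefin can form later.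
- Gain: ring A holds no C=C bond while C7=C8 is dihydroxylated, and the strained ketone is the only group of the late intermediate that a diazoalkane attacks.
- Stereochemistry: C5 comes from the starting ketone. C10 is set by conjugate hydride anti to C19, C9 by β-face enolate alkylation, C6 by axial hydride, C7 and C8 by β-face OsO4 addition, and E-C11=C12 by the phosphonate olefination.

Key step: step 13

Assumption: both antipodes of the Hajos–Parrish ketone and 4-(bromomethyl)furan-2(5H)-one are taken as articles of commerce.
Numbering: clerodane numbering throughout (C17 on C8, C18 on C4, C19 on C5, C20 and C11 on C9). In the hydrindanes the small ring is C10–C1–C2–C4–C5. α is the face of the C5 methyl group and β is the face of H-10.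

**Step 1**
Reactants: 1 (R)-7a-methyl-2,3,7,7a-tetrahydro-1H-indene-1,5(6H)-dione
Product: 2 C4 ethylene ketal of 1 (C8 enone with C9=C10 kept)
Conditions: TMSOCH2CH2OTMS, TMSOTf (cat.), CH2Cl2, −78 °C
Reagents that add atoms: 1,2-bis(trimethylsilyloxy)ethane C[Si](C)(C)OCCO[Si](C)(C)C
Why: Silyl-triflate-catalysed ketalisation under kinetic control should take the saturated cyclopentanone and leave the less electrophilic conjugated ketone, and it creates no stereocentre.

**Step 2**
Reactants: 2 C4 ketal enone
Product: 3 trans-hydrindan-8-one C4 ketal (10β-H, 5α-methyl)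
Conditions: i-Bu2AlH, t-BuCu (20 mol %, from CuI and t-BuLi), HMPA–THF, −50 °C; aq NH4Cl
Reagents that add atoms: none
Why: In this alkylcopper-mediated conjugate hydroalumination the bulky hydride carrier should reach C10 from the β face, opposite the angular C19 methyl group, which sets 10β-H and the trans fusion as known for closely related 7a-methylhydrindenones.

**Step 3**
Reactants: 3 trans-hydrindan-8-one ketal
Product: 4 trans-hydrind-6-en-8-one C4 ketal (C6=C7 enone)
Conditions: LiN(i-Pr)2, THF, −78 °C; PhS(Cl)=N-t-Bu, −78 °C
Reagents that add atoms: none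
Why: Kinetic deprotonation of the trans-fused ketone should occur at C7, away from the ring fusion, and the sulfinimidoyl chloride turns this enolate into the enone by S-addition and syn elimination (Mukaiyama dehydrogenation).

**Step 4**
Reactants: 4 C6=C7 enone ketal
Product: 5 9β-methyl derivative of 4 (9α-H)
Conditions: LiN(i-Pr)2, THF, −78 °C; MeI, −78 → 0 °C
Reagents that add atoms: iodomethane CI
Why: C9 is the only acidic position of this 4,4-disubstituted cyclohexenone, so α′-enolate alkylation should give the 9-methyl ketone with the methyl group entering from the open β face (the centre is planarised again in step 5).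

**Step 5**
Reactants: 5 9β-methyl enone ketal
Product: 6 9β-(benzyloxymethyl)-9α-methyl enone ketal (C9 quaternary)
Conditions: LiN(i-Pr)2, THF–HMPA, −78 → 0 °C; BnOCH2Cl, −78 → −20 °C
Reagents that add atoms: benzyl chloromethyl ether ClCOCc1ccccc1
Why: In this alkylation of the tetrasubstituted cross-conjugated enolate the α face at C9 is closed by the syn-axial C19 methyl group, so the electrophile should enter from the β face and push C20 into the axial α position, as in reductive alkylations of angular-methyl bicyclic enones.

**Step 6**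
Reactants: 6 C9-quaternary enone ketal
Product: 7 tertiary allylic alcohol (8-methyl-8-ol, C6=C7; 8β-methyl and 8α-OH expected)
Conditions: MeLi, Et2O, −78 °C
Reagents that add atoms: methyllithium [Li]C
Why: Methyllithium should add 1,2 to this non-enolisable enone, and the configuration of the new carbinol centre does not matter because it is lost in step 7.

**Step 7**
Reactants: 7 tertiary allylic alcohol
Product: 8 transposed enone (C6 ketone, C7=C8 bearing C17)
Conditions: pyridinium chlorochromate [C5H5NH][CrO3Cl], NaOAc, 4 Å MS, CH2Cl2, 23 °C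
Reagents that add atoms: none
Why: In the Babler–Dauben oxidative transposition the tertiary chromate ester should shift [3,3] to C6 and be oxidised there, which moves the oxygen to C6 and leaves C17 on the new C7=C8 bond.

**Step 8**
Reactants: 8 C6 enone
Product: 9 6α-allylic alcohol
Conditions: NaBH4, CeCl3·7H2O, MeOH, −78 → 0 °C
Reagents that add atoms: none
Why: In the Luche 1,2-reduction hydride should add axially from the β face, because the α face of C6 is blocked by the neighbouring axial C19 methyl group, and give the equatorial 6α-alcohol.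

**Step 9**
Reactants: 9 6α-allylic alcohol
Product: 10 6α-acetate
Conditions: Ac2O, DMAP (cat.), pyridine, 23 °C
Reagents that add atoms: acetic anhydride CC(=O)OC(C)=O
Why: This is a DMAP-catalysed acylation of the only hydroxy group.

**Step 10**
Reactants: 10 6α-acetate
Product: 11 6α-acetoxy-7β,8β-diol (C17 α)
Conditions: OsO4 (10 mol %), NMO, MeSO2NH2, acetone–H2O, 23 °C
Reagents that add atoms: N-methylmorpholine N-oxide C[N+]1([O-])CCOCC1; water O (both oxygens pass through OsO4, O=[Os](=O)(=O)=O)
Why: Upjohn dihydroxylation should add syn to the only C=C bond from the β face, anti to the allylic 6α-acetoxy group and away from the two axial α methyl groups C19 and C20, which sets 7β-OH and 8β-OH.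

**Step 11**
Reactants: 11 6α-acetoxy-7β,8β-diol
Product: 12 6α-acetoxy-7β-isobutyryloxy-8β-ol C4 ketal
Conditions: (i-PrCO)2O, DMAP, Et3N, CH2Cl2, 23 °C
Reagents that add atoms: isobutyric anhydride CC(C)C(=O)OC(=O)C(C)C
Why: DMAP-catalysed acylation should differentiate on steric grounds, so that the secondary equatorial 7β-OH reacts and the tertiary axial 8β-OH does not.

**Step 12**
Reactants: 12 ketal diester
Product: 13 trans-hydrindan-4-one diester (free cyclopentanone)
Conditions: 1 M HCl, THF, 23 °C
Reagents that add atoms: water O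
Why: Dilute acid should hydrolyse the dioxolane while the esters, the benzyl ether and the tertiary alcohol (deactivated by the vicinal acyloxy group) survive.

**Step 13**
Reactants: 13 trans-hydrindan-4-one diester
Product: 15 trans-decal-4-one diester (ring A six-membered), via C3-silyl ketone 14 (not isolated)
Conditions: TMSCHN2, BF3·OEt2, CH2Cl2, −78 → −30 °C; then 1 M HCl, THF, 23 °C
Reagents that add atoms: (trimethylsilyl)diazomethane C[Si](C)(C)C=[N+]=[N-]
Why: The Lewis acid activates the only ketone, the nucleophilic diazo carbon adds to C4, and in the β-oxido diazonium ion the C2–C4 bond shifts to the new carbon (C3) as N2 leaves, so that the ring C10–C1–C2–C4–C5 becomes six-membered ring A; acid then replaces the C3 silyl group of 14 by hydrogen. The closest known reaction type is the Tiffeneau–Demjanov-type (Büchner–Curtius–Schlotterbeck) homologation of cyclopentanones, shown in particular on trans-hydrindan-1-ones with an α-quaternary carbon (D-homoannulation of 17-oxo steroids), where the carbonyl group stays next to the quaternary centre. No ring is closed anew: an existing ring is enlarged by a 1,2-shift with retention at the migrating CH2, and ring B is not touched. No lasting stereocentre is made (the C3 silyl epimers of 14 converge on 15), and C5 and C10, which take no part in the shift, keep the trans fusion. Regioselectivity (C2 against C5 migration) is secured by the substrate, because the fully substituted C5 migrates far more slowly than a CH2 group in Lewis-acid-promoted diazoalkane insertions, and chemoselectivity follows from the inertness of the two esters, the ether and the hindered tertiary alcohol. A second insertion should be held back because 14 is an unstrained cyclohexanone flanked by C5 and by the silyl-bearing C3.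

**Step 14**
Reactants: 15 trans-decal-4-one diester
Product: 16 11-hydroxy decal-4-one diester
Conditions: H2 (1 atm), Pd/C, EtOAc, 23 °C
Reagents that add atoms: none
Why: The benzyl ether is removed by hydrogenolysis at a stage where the molecule holds no C=C bond.

**Step 15**
Reactants: 16 11-hydroxy decal-4-one
Product: 17 4(18)-exomethylene diol diester
Conditions: Zn, CH2Br2, TiCl4, THF–CH2Cl2, 0 → 23 °C
Reagents that add atoms: dibromomethane BrCBr
Why: The gem-dizinc/titanium reagent of the Takai–Lombardo methylenation is non-basic, attacks hindered enolisable ketones and spares esters.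

**Step 16**
Reactants: 17 4(18)-exomethylene compound
Product: 18 3-ene (C3=C4 bearing C18), 11-ol
Conditions: RhCl3·3H2O (10 mol %), EtOH, 75 °C
Reagents that add atoms: none
Why: Rhodium-hydride addition–elimination should move the exocyclic double bond into the ring, and because C5 is quaternary the trisubstituted C3=C4 olefin is the only endocyclic isomer and the thermodynamic sink.

**Step 17**
Reactants: 18 3-en-11-ol
Product: 19 3-en-11-al
Conditions: Dess–Martin periodinane, NaHCO3, CH2Cl2, 0 → 23 °C
Reagents that add atoms: none
Why: Dess–Martin oxidation should take the only oxidisable (primary) alcohol under buffered, non-basic conditions that give the β-hydroxy aldehyde no chance of retro-aldol cleavage.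

**Step 18**
Reactants: 20 4-(bromomethyl)furan-2(5H)-one
Product: 21 diethyl [(5-oxo-2,5-dihydrofuran-3-yl)methyl]phosphonate
Conditions: P(OEt)3, toluene, 110 °C
Reagents that add atoms: triethyl phosphite CCOP(OCC)OCC
Why: This is a Michaelis–Arbuzov reaction of a primary allylic bromide.

**Step 19**
Reactants: 19 3-en-11-al; 21 butenolide phosphonate
Product: 22 target, 6α-acetoxy-8β-hydroxy-7β-isobutyryloxy-cleroda-3,11E,13-trien-15,16-olide
Conditions: 21, LiN(SiMe3)2, THF, −78 °C; then 19, −78 → 0 °C
Reagents that add atoms: none
Why: The vinylogously stabilised phosphonate anion of this Horner–Wadsworth–Emmons olefination is too weak a base to touch the esters or the tertiary alcohol and should give the E C11=C12 bond.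

**Compound list**
1 | (R)-7a-methyl-2,3,7,7a-tetrahydro-1H-indene-1,5(6H)-dione | C1CC(=O)C=C2CCC(=O)[C@]12C | starting material
2 | C4 ethylene ketal of 1 | C1CC(=O)C=C2CCC3(OCCO3)[C@]12C | intermediate
3 | trans-hydrindan-8-one C4 ketal (10β-H) | C1CC(=O)C[C@H]2CCC3(OCCO3)[C@]12C | intermediate
4 | trans-hydrind-6-en-8-one C4 ketal | C1=CC(=O)C[C@H]2CCC3(OCCO3)[C@]12C | intermediate
5 | 9β-methyl enone ketal | C1=CC(=O)[C@H](C)[C@H]2CCC3(OCCO3)[C@]12C | intermediate
6 | 9β-(benzyloxymethyl)-9α-methyl enone ketal | C1=CC(=O)[C@](C)(COCc3ccccc3)[C@H]2CCC4(OCCO4)[C@]12C | intermediate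
7 | 8-methyl-8-ol, C6=C7 (8α-OH expected) | C1=C[C@@](C)(O)[C@](C)(COCc3ccccc3)[C@H]2CCC4(OCCO4)[C@]12C | intermediate
8 | 6-oxo-7-ene with 8-methyl | O=C1C=C(C)[C@](C)(COCc3ccccc3)[C@H]2CCC4(OCCO4)[C@]12C | intermediate
9 | 6α-ol | O[C@H]1C=C(C)[C@](C)(COCc3ccccc3)[C@H]2CCC4(OCCO4)[C@]12C | intermediate
10 | 6α-acetate | CC(=O)O[C@H]1C=C(C)[C@](C)(COCc3ccccc3)[C@H]2CCC4(OCCO4)[C@]12C | intermediate
11 | 6α-acetoxy-7β,8β-diol | CC(=O)O[C@H]1[C@H](O)[C@](C)(O)[C@](C)(COCc3ccccc3)[C@H]2CCC4(OCCO4)[C@]12C | intermediate
12 | 6α-acetoxy-7β-isobutyryloxy-8β-ol ketal | CC(=O)O[C@H]1[C@H](OC(=O)C(C)C)[C@](C)(O)[C@](C)(COCc3ccccc3)[C@H]2CCC4(OCCO4)[C@]12C | intermediate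
13 | trans-hydrindan-4-one diester | CC(=O)O[C@H]1[C@H](OC(=O)C(C)C)[C@](C)(O)[C@](C)(COCc3ccccc3)[C@H]2CCC(=O)[C@]12C | intermediate
14 | 3-(trimethylsilyl)-trans-decal-4-one diester (C3 epimers) | CC(=O)O[C@H]1[C@H](OC(=O)C(C)C)[C@](C)(O)[C@](C)(COCc3ccccc3)[C@H]2CCC([Si](C)(C)C)C(=O)[C@]12C | intermediate
15 | trans-decal-4-one diester | CC(=O)O[C@H]1[C@H](OC(=O)C(C)C)[C@](C)(O)[C@](C)(COCc3ccccc3)[C@H]2CCCC(=O)[C@]12C | intermediate
16 | 11-hydroxy trans-decal-4-one diester | CC(=O)O[C@H]1[C@H](OC(=O)C(C)C)[C@](C)(O)[C@](C)(CO)[C@H]2CCCC(=O)[C@]12C | intermediate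
17 | 4(18)-exomethylene 8,11-diol diester | CC(=O)O[C@H]1[C@H](OC(=O)C(C)C)[C@](C)(O)[C@](C)(CO)[C@H]2CCCC(=C)[C@]12C | intermediate
18 | 3-ene 8,11-diol diester | CC(=O)O[C@H]1[C@H](OC(=O)C(C)C)[C@](C)(O)[C@](C)(CO)[C@H]2CCC=C(C)[C@]12C | intermediate
19 | 3-en-11-al | CC(=O)O[C@H]1[C@H](OC(=O)C(C)C)[C@](C)(O)[C@](C)(C=O)[C@H]2CCC=C(C)[C@]12C | intermediate
20 | 4-(bromomethyl)furan-2(5H)-one | BrCC1=CC(=O)OC1 | starting material
21 | diethyl [(5-oxo-2,5-dihydrofuran-3-yl)methyl]phosphonate | CCOP(=O)(CC1=CC(=O)OC1)OCC | intermediate
22 | CNP0207114.1 | CC(=O)O[C@H]1[C@H](OC(=O)C(C)C)[C@](C)(O)[C@](C)(/C=C/C2=CC(=O)OC2)[C@H]2CCC=C(C)[C@]12C | target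

Total step count: 19. Longest linear sequence: 18 (steps 1–17 and 19).

**Steps most likely to fail**

Step 13. Addition of the diazoalkane to the neopentyl-type carbonyl may be too slow, so that oxirane formation or Lewis-acid damage to the tertiary alcohol takes over. The fallback sets out from 13 and brings in the carbon through a cyclopropanol-type (Saegusa-type) ring enlargement.
- TMSOTf/Et3N should give the bis-silylated enol ether F1.
- Et2Zn/CH2I2 (Simmons–Smith reaction on the β face) should give the siloxycyclopropane F2.
- FeCl3 in DMF should open the internal C2–C4 bond to the ring-enlarged 2-chloro ketone F3.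
- DBU should give the 2-en-4-one F4.
- H2 over Pd/C should saturate the enone and remove the benzyl group at once, so the route is rejoined at 16.

Step 5. O-alkylation by the hard chloromethyl ether, or no reaction of the crowded enolate, may prevail over C-alkylation. The fallback sets out from 5.
- LiN(i-Pr)2/TMSCl should give the silyl dienol ether F5.
- Aqueous formaldehyde with Sc(OTf)3 (Mukaiyama aldol hydroxymethylation, again from the β face) should give the 9β-hydroxymethyl ketone F6.
- Benzyl trichloroacetimidate with catalytic TfOH should return to the route at 6.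

Step 19. Slow addition to the neopentyl aldehyde may let retro-aldol cleavage or deprotonation of the butenolide ring CH2 compete. The fallback sets out from 19.
- CrCl2/LiI with Cl2CHB(pin) (Takai–Utimoto olefination) should give the E-alkenyl boronate F7.
- Suzuki–Miyaura coupling of F7 with commercial 4-bromofuran-2(5H)-one (Pd(PPh3)4, aq K3PO4, THF) should arrive at 22.

Further compounds
F1 | step 13 | 4-(trimethylsilyloxy)hydrind-2(4)-ene, 8-O-trimethylsilyl ether | CC(=O)O[C@H]1[C@H](OC(=O)C(C)C)[C@](C)(O[Si](C)(C)C)[C@](C)(COCc3ccccc3)[C@H]2CC=C(O[Si](C)(C)C)[C@]12C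
F2 | step 13 | 2,4-methano (β) siloxycyclopropane, 8-O-trimethylsilyl ether | CC(=O)O[C@H]1[C@H](OC(=O)C(C)C)[C@](C)(O[Si](C)(C)C)[C@](C)(COCc3ccccc3)[C@H]2C[C@@H]3C[C@]3(O[Si](C)(C)C)[C@]12C
F3 | step 13 | 2-chloro-trans-decal-4-one diester (C2 epimers) | CC(=O)O[C@H]1[C@H](OC(=O)C(C)C)[C@](C)(O)[C@](C)(COCc3ccccc3)[C@H]2CC(Cl)CC(=O)[C@]12C
F4 | step 13 | trans-octal-2-en-4-one diester | CC(=O)O[C@H]1[C@H](OC(=O)C(C)C)[C@](C)(O)[C@](C)(COCc3ccccc3)[C@H]2CC=CC(=O)[C@]12C
F5 | step 5 | 8-(trimethylsilyloxy)-6,8-diene ketal | C1=CC(O[Si](C)(C)C)=C(C)[C@H]2CCC3(OCCO3)[C@]12C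
F6 | step 5 | 9β-(hydroxymethyl)-9α-methyl enone ketal | C1=CC(=O)[C@](C)(CO)[C@H]2CCC3(OCCO3)[C@]12C
F7 | step 19 | E-11-alkenyl pinacol boronate | CC(=O)O[C@H]1[C@H](OC(=O)C(C)C)[C@](C)(O)[C@](C)(/C=C/B3OC(C)(C)C(C)(C)O3)[C@H]2CCC=C(C)[C@]12C
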